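**Retrosynthetic overview**
1. Target ⇒ boron-mediated Knoevenagel of feruloylacetone (14) with the terpenyl vanillin ether 12.
2. 12 ⇒ Mitsunobu inversion of diol 10 with vanillin (11). 10 ⇒ Luche reduction of hydroxy-enone 9.
3. 9 ⇒ hydroxyl-directed hydrogenation of exocyclic methylene 8, which sets the side-chain CH(CH3) centre. 8 ⇒ photooxygenation of the silyl dienol ether of 6, which sets C4–OH anti to the side chain.
4. 6 ⇒ (R)-carvone (1) by ene reaction with CH2O, iodination and Negishi coupling.
5. No ring is built. The cyclohexene ring and its C5 centre come from carvone; the only other ring is a transient bicyclic endoperoxide in step 5.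

Assumption: TBSOTf/Et3N gives the extended C1-silyloxy-1,3-diene, and the ene reaction occurs at the isopropenyl methyl without touching C5.

---

**Step 1**
Reactants: 1 (R)-(−)-carvone; 2 paraformaldehyde
Product: 3 (5R)-5-(4-hydroxybut-1-en-2-yl)-2-methylcyclohex-2-en-1-one
Conditions: (CH2O)n, Me2AlCl, CH2Cl2, −78 → 0 °C
Reagents that add atoms: formaldehyde, C=O
Why: Lewis-acid carbonyl-ene reaction of the 1,1-disubstituted alkene gives the homoallylic alcohol with a new exocyclic methylene; C5 is untouched and stays R.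

**Step 2**
Reactants: 3
Product: 4 (5R)-5-(4-iodobut-1-en-2-yl)-2-methylcyclohex-2-en-1-one
Conditions: I2, PPh3, imidazole, CH2Cl2, 0 °C → rt
Reagents that add atoms: iodine, II
Why: Appel-type (Garegg–Samuelsson) iodination of the primary alcohol; the enone and alkene are inert.

**Step 3**
Reactants: 4; 5 2-methylprop-1-en-1-ylmagnesium bromide (converted in situ to the alkenylzinc)
Product: 6 (5R)-2-methyl-5-(6-methylhepta-1,5-dien-2-yl)cyclohex-2-en-1-one
Conditions: 5, then ZnBr2, THF, 0 °C; then 4, Pd-PEPPSI-IPent (3 mol%), THF/NMP, rt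
Reagents that add atoms: 2-methylprop-1-en-1-ylzinc bromide, CC(C)=C[Zn]Br
Why: Negishi C(sp3)–C(sp2) coupling completes the C15 skeleton; the organozinc does not add to the enone, and no stereocentre is involved.

**Step 4**
Reactants: 6
Product: 7 tert-butyl(dimethyl){[(5S)-2-methyl-5-(6-methylhepta-1,5-dien-2-yl)cyclohexa-1,3-dien-1-yl]oxy}silane
Conditions: TBSOTf, Et3N, CH2Cl2, 0 °C (used crude, cold)
Reagents that add atoms: TBSOTf, CC(C)(C)[Si](C)(C)OS(=O)(=O)C(F)(F)F
Why: thermodynamic γ-enolisation and silylation converts the enone into the electron-rich cyclohexa-1,3-diene needed for [4+2]; C5 is unchanged (the descriptor changes to S only through CIP priorities).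

**Step 5**
Reactants: 7
Product: 8 (4S,5R)-4-hydroxy-2-methyl-5-(6-methylhepta-1,5-dien-2-yl)cyclohex-2-en-1-one
Conditions: O2, TPP (1 mol%), white LEDs, CH2Cl2, −78 °C; then PPh3, TBAF/AcOH (1:1), THF, −78 → 0 °C
Reagents that add atoms: dioxygen, O=O
Why: singlet oxygen adds across C1/C4 of the diene on the face anti to the C5 side chain, so the new C4–O bond is trans to it. Proposed new method: the electron-rich silyl dienol ether reacts with 1O2 in [4+2] fashion much faster than the isolated 1,1-disubstituted and prenyl alkenes. The resulting C1 silyl peroxyketal ionises with assistance from the siloxy lone pair, is desilylated by fluoride to give the γ-hydroperoxy enone, and PPh3 reduces O–O to C4–OH with retention. The closest known reactions are cyclohexadiene endoperoxide formation/Kornblum–DeLaMare chemistry and Rubottom oxidation; here they are combined on an extended silyl dienol ether as a γ-hydroxylation of an enone.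

**Step 6**
Reactants: 8
Product: 9 (4R,5R)-4-hydroxy-2-methyl-5-[(2S)-6-methylhept-5-en-2-yl]cyclohex-2-en-1-one
Conditions: [Ir(cod)(PCy3)(py)]PF6 (5 mol%), H2 (1 atm), CH2Cl2, 23 °C
Reagents that add atoms: none
Why: Crabtree–Evans hydroxyl-directed hydrogenation. In the A(1,2)-preferred conformer (C5–H eclipsing the C7′–CH2R bond), C4 and its OH lie on one alkene face; Ir chelated by C4–OH delivers H2 to that face and gives the (S) CH(CH3) centre. The remote prenyl alkene and the electron-poor enone alkene are reduced more slowly.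

**Step 7**
Reactants: 9
Product: 10 (1R,4R,5R)-2-methyl-5-[(2S)-6-methylhept-5-en-2-yl]cyclohex-2-ene-1,4-diol
Conditions: NaBH4, CeCl3·7H2O, MeOH, −78 °C
Reagents that add atoms: none
Why: Luche 1,2-reduction by axial hydride attack gives the equatorial C1–OH cis to the C5 side chain, as in the carvone → cis-carveol reduction. This is the configuration needed for inversion in step 8.

**Step 8**
Reactants: 10; 11 vanillin (4-hydroxy-3-methoxybenzaldehyde)
Product: 12 4-{[(1S,4R,5R)-4-hydroxy-2-methyl-5-[(2S)-6-methylhept-5-en-2-yl]cyclohex-2-en-1-yl]oxy}-3-methoxybenzaldehyde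
Conditions: 11, PPh3, DIAD, THF, 0 °C → rt
Reagents that add atoms: vanillin, COc1cc(C=O)ccc1O
Why: Mitsunobu etherification proceeds by SN2 with inversion, turning the cis C1 alcohol into the trans aryl ether; the less hindered C1–OH reacts in preference to the C4–OH next to the branched C5.

**Step 9**
Reactants: 13 acetylacetone (pentane-2,4-dione); 11 vanillin
Product: 14 (5E)-6-(4-hydroxy-3-methoxyphenyl)hex-5-ene-2,4-dione (feruloylacetone)
Conditions: 13 (3 equiv), B2O3, EtOAc, 40 °C; then 11, B(OBu)3, n-BuNH2, 40 °C; then 10% aq. AcOH, 50 °C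
Reagents that add atoms: none beyond the reactants (boron reagents are lost on hydrolysis)
Why: Pabon boron-complex Knoevenagel condensation; excess 13 limits double condensation, and the E enone forms.

**Step 10**
Reactants: 12; 14
Product: 15 Terpecurcumin B
Conditions: 14, B2O3, EtOAc, 40 °C; then 12, B(OBu)3, n-BuNH2, 40 °C; then 10% aq. AcOH, 50 °C
Reagents that add atoms: none
Why: the same boron-mediated Knoevenagel of the remaining methyl ketone with aldehyde 12 gives the (E,E)-dienone/enol of curcumin type; the terpene stereocentres are not involved and the mild acid workup keeps the allylic aryl ether intact.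

---

**Compound list**

| No. | Name | SMILES | Role |
|---|---|---|---|
| 1 | (R)-(−)-carvone | O=C1C[C@H](C(C)=C)CC=C1C | starting material |
| 2 | paraformaldehyde (as CH2O) | C=O | starting material |
| 3 | (5R)-5-(4-hydroxybut-1-en-2-yl)-2-methylcyclohex-2-en-1-one | O=C1C[C@H](C(=C)CCO)CC=C1C | intermediate |
| 4 | (5R)-5-(4-iodobut-1-en-2-yl)-2-methylcyclohex-2-en-1-one | O=C1C[C@H](C(=C)CCI)CC=C1C | intermediate |
| 5 | 2-methylprop-1-en-1-ylmagnesium bromide | CC(C)=C[Mg]Br | starting material |
| 6 | (5R)-2-methyl-5-(6-methylhepta-1,5-dien-2-yl)cyclohex-2-en-1-one | O=C1C[C@H](C(=C)CCC=C(C)C)CC=C1C | intermediate |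
| 7 | TBS silyl dienol ether of 6 | C=C(CCC=C(C)C)[C@H]1CC(O[Si](C)(C)C(C)(C)C)=C(C)C=C1 | intermediate |
| 8 | (4S,5R)-4-hydroxy-2-methyl-5-(6-methylhepta-1,5-dien-2-yl)cyclohex-2-en-1-one | O=C1C[C@H](C(=C)CCC=C(C)C)[C@@H](O)C=C1C | intermediate |
| 9 | (4R,5R)-4-hydroxy-2-methyl-5-[(2S)-6-methylhept-5-en-2-yl]cyclohex-2-en-1-one | O=C1C[C@H]([C@@H](C)CCC=C(C)C)[C@@H](O)C=C1C | intermediate |
| 10 | (1R,4R,5R)-2-methyl-5-[(2S)-6-methylhept-5-en-2-yl]cyclohex-2-ene-1,4-diol | O[C@@H]1C[C@H]([C@@H](C)CCC=C(C)C)[C@@H](O)C=C1C | intermediate |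
| 11 | vanillin | COc1cc(C=O)ccc1O | starting material |
| 12 | 4-{[(1S,4R,5R)-4-hydroxy-2-methyl-5-[(2S)-6-methylhept-5-en-2-yl]cyclohex-2-en-1-yl]oxy}-3-methoxybenzaldehyde | COc1cc(C=O)ccc1O[C@H]2C[C@H]([C@@H](C)CCC=C(C)C)[C@@H](O)C=C2C | intermediate |
| 13 | acetylacetone | CC(=O)CC(C)=O | starting material |
| 14 | (5E)-6-(4-hydroxy-3-methoxyphenyl)hex-5-ene-2,4-dione | CC(=O)CC(=O)/C=C/c1ccc(O)c(OC)c1 | intermediate |
| 15 | Terpecurcumin B | COc1cc(/C=C/C(=O)/C=C(O)/C=C/c2ccc(O[C@H]3C[C@H]([C@@H](C)CCC=C(C)C)[C@@H](O)C=C3C)c(OC)c2)ccc1O | target |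

**Total step count:** 10

**Longest linear sequence:** 9 steps (1 → 3 → 4 → 6 → 7 → 8 → 9 → 10 → 12 → 15, via steps 1–8 and 10)

**Three steps most likely to fail**
1. **Step 5 (proposed new photooxygenation).**
   - Risks: 1O2 ene or [2+2] reactions on the prenyl alkene or enol ether; wrong dienol regiochemistry; base-sensitive γ-hydroxy enone.
   - Fallback (known chemistry): replace the pericyclic step with polar electrophilic O-transfer, a vinylogous Rubottom oxidation of 7 with DMDO or a Davis oxaziridine. The fully substituted α-carbon steers attack to C4, anti to the side chain.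
2. **Step 6 (directed hydrogenation).**
   - Risks: Ir–H alkene isomerisation, reduction of the enone or prenyl alkene, and a modest dr at C7′.
   - Fallback: use non-directed HAT hydrogenation (Mn or Fe/PhSiH3) of 8 and separate the C7′ epimers at diol 10.
3. **Step 8 (mono-Mitsunobu of diol 10).**
   - Risks: C4-ether formation, SN2′ attack, or elimination.
   - Fallback: silylate C4–OH of 9 (TBSOTf, 2,6-lutidine), then do Luche reduction and Mitsunobu on the single remaining OH, then remove TBS with TBAF.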